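Matter in a closed flask is conserved, so what the readings miss still stands in forms they do not show.

| flask | substrate | temperature | remark | time |
|---|---|---|---|---|
| grey | 0.20 M | 90 °C | run made earlier |  |
| north-west | 0.10 M |  | at 90 °C throughout | 150 h |
| north-east | 0.10 M |  | at 90 °C until 20 h, from then on at 120 °C | 40 h |

- grey (time / h: target / %, substrate / %): 1.00: 0, 83.0; 2.00: 0.7, 70.9; 3.00: 0, 62.4; 6.00: 1.2, 42.7; 12.0: 5.3, 27.9

(readings scatter by 0.5 percentage points)

- the numbers in the tables scatter with a standard deviation of 0.5 percentage points
- the earlier runs do not show what temperature does; that part of a forecast is a guess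

- which one finishes higher in amount of target, in percent of the substrate charged ("neither" within 2 percentage points) (north-west / north-east / neither)
- amount of target at the end, in percent of the substrate charged, north-west
- amount of target at the end, in percent of the substrate charged, north-east

In the grey run at 12.0 h, substrate and target leave 66.8% of the charge unseen, so target appears to come through a hidden pool. Between 6.00 h and 12.0 h target rises 4.1 percentage points while the pool averages 61.5%, which reads as a first-order exit of 0.0111 h⁻¹, with the scatter of two readings in it.

That exit times the time is the turnover count, 1.67 for north-west. One minus exp(−count) then reckons the share of the charge finished, 81.1% in north-west, with target some part of it. But the runs do not show temperature, so for north-east a guessed factor of 8 after the change gives a count of 2.00, higher than north-west's. This reckoning therefore expects north-east to finish higher.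

The forecast says north-east, with 63% (50% to 74%) for north-west and 78% (55% to 92%) for north-east, the latter “unless side losses intervene”.

The simulation gives 42.3% in north-west and 59.0% in north-east, so north-east finishes higher.

    intermediate A ⇌ intermediate D (K = 1.60, k = 0.0650 h⁻¹, Ea = 109 kJ mol⁻¹, ΔH = −76.0 kJ mol⁻¹)
    intermediate C → target (k = 0.0800 h⁻¹, Ea = 112 kJ mol⁻¹)
    intermediate A → intermediate C (k = 0.130 h⁻¹, Ea = 126 kJ mol⁻¹)
    substrate + target → side product (k = 0.790 L mol⁻¹ h⁻¹, Ea = 87.0 kJ mol⁻¹)
    target ⇌ isomer of the product (K = 0.190, k = 0.0720 h⁻¹, Ea = 108 kJ mol⁻¹, ΔH = −13.0 kJ mol⁻¹)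
    substrate ⇌ intermediate B (K = 1.10, k = 0.0960 h⁻¹, Ea = 110 kJ mol⁻¹, ΔH = −13.0 kJ mol⁻¹)
    substrate ⇌ intermediate A (K = 0.800, k = 0.0940 h⁻¹, Ea = 107 kJ mol⁻¹, ΔH = 4.00 kJ mol⁻¹)
    intermediate C ⇌ intermediate E (K = 3.90, k = 0.0130 h⁻¹, Ea = 128 kJ mol⁻¹, ΔH = 18.0 kJ mol⁻¹)
    (constants at 90 °C)

North-west ends with 86.3% of the charge in target, side product and isomer of the product, beside the count's 81.1%; side product, counted as two, holds 36.0%. At 12.9 h north-west makes target 3.89 times faster than it uses it up, each step taken net, and at the end target's half-life against side product, 41 d, is long against 150 h.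

A neighbour of north-west charged with [substrate] = 0.17 M has the same count, 1.67, since a first-order count holds no concentration, so again 81.1% is reckoned finished. That neighbour computes to 88.0% finished, with target at 34.8% and side product at 46.7%, against 42.3% and 36.0% in north-west.

The earlier runs and the new flask are calculated with made-up constants; the scatter is artificial.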